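**Retrosynthetic overview**
1. The last bonds cut are the two benzyl–oxygen bonds and O1''–C2'' of ring C''; this leads back to a 2,4,6-trihydroxyphenyl 1,3-diketone.
2. Key disconnection: C4a''–C8a'' of ring A''. Ring A'' (C4a'', C5'', C6'', C7'', C8'', C8a'') is a phloroglucinol with oxygen on C5'', C7'' and C8a'' and the acyl carbon C4'' on C4a''. It is folded by Claisen condensation from a 3,5,7,9-tetraoxo ester masked as a 4-hydroxy-2-pyrone. Since C5''–OH and C8a''–OH are equivalent, the later closure of ring C'' has only one outcome.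
3. The chain is cut at C2''–C3'': the trilithium salt of 4-hydroxy-6-(2-oxopropyl)-2-pyrone is acylated by a methyl 4-aryloxybenzoate. The pyrone itself comes from triacetic acid lactone by acetylation (C4''–C4a'').
4. The diaryl ether C8–O–C4''' comes from SNAr of an 8-hydroxyflavone on methyl 4-fluorobenzoate. The 8-hydroxyl is put on acacetin by benzylation, C8 iodination, borylation and oxidation.
5. Ring order: rings A, C and B of the methoxyflavone unit and the phenylene ring are purchased; ring A'' is formed in step 8 and ring C'' in step 9.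

Key step: step 8

Remark: the target has no stereocentre, so no configuration has to be set. Locants with two primes belong to the 5,7-dihydroxyflavone unit and those with three primes to its phenylene ring.

**Step 1**
Reactants: 1 acacetin (5,7-dihydroxy-2-(4-methoxyphenyl)-4H-chromen-4-one)
Product: 2 5,7-bis(benzyloxy)-2-(4-methoxyphenyl)-4H-chromen-4-one
Conditions: BnBr (3 equiv), K2CO3, DMF, 80 °C
Reagents that add atoms: benzyl bromide, BrCc1ccccc1
Why: Williamson ether synthesis, in which carbonate deprotonates both phenols and each phenoxide displaces bromide by SN2; heating in DMF is needed only for the hydrogen-bonded 5-OH, and nothing else in acacetin is alkylated.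

**Step 2**
Reactants: 2 5,7-bis(benzyloxy)-2-(4-methoxyphenyl)-4H-chromen-4-one
Product: 3 5,7-bis(benzyloxy)-8-iodo-2-(4-methoxyphenyl)-4H-chromen-4-one
Conditions: NIS (1.1 equiv), CF3CO2H (cat.), MeCN, 0 °C → rt
Reagents that add atoms: N-iodosuccinimide, O=C1CCC(=O)N1I
Why: Electrophilic aromatic iodination should go to ring A, the only phloroglucinol-type ring, and in fully O-alkylated 5,7-dioxygenated flavones to C8 (ortho to O1 and 7-OBn, para to 5-OBn) rather than to C6, which lies between two benzyloxy groups.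

**Step 3**
Reactants: 3 5,7-bis(benzyloxy)-8-iodo-2-(4-methoxyphenyl)-4H-chromen-4-one
Product: 4 5,7-bis(benzyloxy)-2-(4-methoxyphenyl)-8-(4,4,5,5-tetramethyl-1,3,2-dioxaborolan-2-yl)-4H-chromen-4-one
Conditions: B2pin2, PdCl2(dppf) (5 mol %), KOAc, 1,4-dioxane, 90 °C
Reagents that add atoms: bis(pinacolato)diboron, CC1(C)OB(OC1(C)C)B1OC(C)(C)C(C)(C)O1
Why: Miyaura borylation, in which oxidative addition of the C8–I bond to palladium, acetate-assisted transmetalation from the diboron and reductive elimination give the aryl boronate, while KOAc is too weak a base to harm the chromone or the benzyl ethers.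

**Step 4**
Reactants: 4 5,7-bis(benzyloxy)-2-(4-methoxyphenyl)-8-(4,4,5,5-tetramethyl-1,3,2-dioxaborolan-2-yl)-4H-chromen-4-one
Product: 5 5,7-bis(benzyloxy)-8-hydroxy-2-(4-methoxyphenyl)-4H-chromen-4-one
Conditions: 30% H2O2, NaOH, THF/H2O, 0 °C; then dil. HCl
Reagents that add atoms: hydrogen peroxide, OO
Why: Boronate oxidation, in which hydroperoxide adds to boron and the aryl group shifts from boron to oxygen with the C8 position retained; this is fast at 0 °C and should leave the chromone C2=C3 bond alone on short exposure.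

**Step 5**
Reactants: 5 5,7-bis(benzyloxy)-8-hydroxy-2-(4-methoxyphenyl)-4H-chromen-4-one; 6 methyl 4-fluorobenzoate
Product: 7 methyl 4-{[5,7-bis(benzyloxy)-2-(4-methoxyphenyl)-4-oxo-4H-chromen-8-yl]oxy}benzoate
Conditions: Cs2CO3, DMSO, 100 °C, N2
Reagents that add atoms: none
Why: Nucleophilic aromatic substitution (SNAr), in which the caesium phenoxide of the only free hydroxyl adds para to the ester group and the Meisenheimer adduct loses fluoride; benzyl ethers, methyl ester and chromone tolerate carbonate in dry DMSO.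

**Step 6**
Reactants: 8 4-hydroxy-6-methyl-2H-pyran-2-one (triacetic acid lactone)
Product: 9 4-hydroxy-6-(2-oxopropyl)-2H-pyran-2-one
Conditions: LiN(iPr)2 (2.1 equiv), THF, −78 → 0 °C; then MeC(O)N(OMe)Me, −78 → 0 °C; aq. HCl
Reagents that add atoms: N-methoxy-N-methylacetamide, CON(C)C(C)=O
Why: Acylation of a dianion, in which the second equivalent of amide base removes a 6-methyl proton of the lithium pyronate and this most nucleophilic carbon attacks the Weinreb amide; the chelated tetrahedral adduct lasts until work-up, so the ketone is neither attacked twice nor able to quench the dianion.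

**Step 7**
Reactants: 9 4-hydroxy-6-(2-oxopropyl)-2H-pyran-2-one; 7 methyl 4-{[5,7-bis(benzyloxy)-2-(4-methoxyphenyl)-4-oxo-4H-chromen-8-yl]oxy}benzoate
Product: 10 6-{4-[4-({5,7-bis(benzyloxy)-2-(4-methoxyphenyl)-4-oxo-4H-chromen-8-yl}oxy)phenyl]-2,4-dioxobutyl}-4-hydroxy-2H-pyran-2-one
Conditions: 9 (2.5 equiv), LiN(iPr)2 (7.5 equiv), THF, −78 → 0 °C; then 7, −78 → 0 °C; cold aq. HCl
Reagents that add atoms: none
Why: Claisen-type C-acylation of a polyanion, in which the terminal methyl carbanion of the trilithium salt of 9 (its least stabilised and most nucleophilic site) adds to the ester carbonyl of 7 and methoxide leaves; the surplus trianion serves as base for the more acidic product, and with no free LiN(iPr)2 left the C3–H and the donor-deactivated C4=O of the chromone in 7 should stay untouched at low temperature.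

**Step 8**
Reactants: 10 6-{4-[4-({5,7-bis(benzyloxy)-2-(4-methoxyphenyl)-4-oxo-4H-chromen-8-yl}oxy)phenyl]-2,4-dioxobutyl}-4-hydroxy-2H-pyran-2-one
Product: 12 1-[4-({5,7-bis(benzyloxy)-2-(4-methoxyphenyl)-4-oxo-4H-chromen-8-yl}oxy)phenyl]-3-(2,4,6-trihydroxyphenyl)propane-1,3-dione, via open-chain methyl tetraoxononanoate 11 (not isolated)
Conditions: Mg(OMe)2 (10 equiv), MeOH, reflux, N2; then cold dil. HCl
Reagents that add atoms: none
Why: Mg(OMe)2 turns 10 into its magnesium enolates and methoxide adds to the lactone carbonyl (pyrone C2), which unmasks the methyl 3,5,7,9-tetraoxo ester 11; the magnesium-bound carbanion at C4a'' (the methylene between the C4'' ketone and the former pyrone C6) then attacks the ester carbon, the future C8a'', and expels the same methoxide, so 12 is an isomer of 10. The closest known reaction is the biomimetic Claisen cyclization of 3,5,7-triketo esters and of 6-(2-oxoalkyl)-4-hydroxy-2-pyrones to acylphloroglucinols under Mg(OMe)2. Ring A'' closes in the 6-exo-trig mode as a 2-acylcyclohexane-1,3,5-trione, and its enolization to the aromatic triol makes the closure irreversible. No stereocentre is formed. The step needs Claisen folding (C4a'' onto the ester) to beat the aldol foldings that would give resorcinol derivatives. Chelation of the poly-β-carbonyl array by divalent magnesium holds C4a'' next to the ester and tempers the ketone electrophiles, the terminus is an ester and not a carboxylate so it stays acylating, and while the pyrone is still closed no aldol ring can form at all.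

**Step 9**
Reactants: 12 1-[4-({5,7-bis(benzyloxy)-2-(4-methoxyphenyl)-4-oxo-4H-chromen-8-yl}oxy)phenyl]-3-(2,4,6-trihydroxyphenyl)propane-1,3-dione
Product: 13 5,7-bis(benzyloxy)-8-[4-(5,7-dihydroxy-4-oxo-4H-chromen-2-yl)phenoxy]-2-(4-methoxyphenyl)-4H-chromen-4-one
Conditions: AcOH, H2SO4 (cat.), 50 °C
Reagents that add atoms: none
Why: Acid-catalysed cyclodehydration (the closing step of a Baker–Venkataraman flavone synthesis), in which an ortho hydroxyl of ring A'' adds to the C2'' ketone and loss of water gives the 4-pyranone; the two ortho hydroxyls are equivalent so only one flavone can form, and a benzyl ether lost to acid here would be removed in step 10 anyway.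

**Step 10**
Reactants: 13 5,7-bis(benzyloxy)-8-[4-(5,7-dihydroxy-4-oxo-4H-chromen-2-yl)phenoxy]-2-(4-methoxyphenyl)-4H-chromen-4-one
Product: 14 8-[4-(5,7-dihydroxy-4-oxo-4H-chromen-2-yl)phenoxy]-5,7-dihydroxy-2-(4-methoxyphenyl)-4H-chromen-4-one (CNP0295851.0)
Conditions: H2 (1 atm), 10% Pd/C, THF/MeOH, rt
Reagents that add atoms: none
Why: Catalytic hydrogenolysis cleaves the two benzylic C–O bonds on palladium, while the methyl ether, the diaryl ether and the chromone double bonds should not be reduced at 1 atm and room temperature.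

**Compound list**
1 | acacetin, 5,7-dihydroxy-2-(4-methoxyphenyl)-4H-chromen-4-one | COc1ccc(-c2cc(=O)c3c(O)cc(O)cc3o2)cc1 | starting material
2 | 5,7-bis(benzyloxy)-2-(4-methoxyphenyl)-4H-chromen-4-one | COc1ccc(-c2cc(=O)c3c(OCc4ccccc4)cc(OCc4ccccc4)cc3o2)cc1 | intermediate
3 | 5,7-bis(benzyloxy)-8-iodo-2-(4-methoxyphenyl)-4H-chromen-4-one | COc1ccc(-c2cc(=O)c3c(OCc4ccccc4)cc(OCc4ccccc4)c(I)c3o2)cc1 | intermediate
4 | 5,7-bis(benzyloxy)-2-(4-methoxyphenyl)-8-(4,4,5,5-tetramethyl-1,3,2-dioxaborolan-2-yl)-4H-chromen-4-one | COc1ccc(-c2cc(=O)c3c(OCc4ccccc4)cc(OCc4ccccc4)c(B4OC(C)(C)C(C)(C)O4)c3o2)cc1 | intermediate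
5 | 5,7-bis(benzyloxy)-8-hydroxy-2-(4-methoxyphenyl)-4H-chromen-4-one | COc1ccc(-c2cc(=O)c3c(OCc4ccccc4)cc(OCc4ccccc4)c(O)c3o2)cc1 | intermediate
6 | methyl 4-fluorobenzoate | COC(=O)c1ccc(F)cc1 | starting material
7 | methyl 4-{[5,7-bis(benzyloxy)-2-(4-methoxyphenyl)-4-oxo-4H-chromen-8-yl]oxy}benzoate | COc1ccc(-c2cc(=O)c3c(OCc4ccccc4)cc(OCc4ccccc4)c(Oc4ccc(C(=O)OC)cc4)c3o2)cc1 | intermediate
8 | 4-hydroxy-6-methyl-2H-pyran-2-one | Cc1cc(O)cc(=O)o1 | starting material
9 | 4-hydroxy-6-(2-oxopropyl)-2H-pyran-2-one | CC(=O)Cc1cc(O)cc(=O)o1 | intermediate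
10 | 6-{4-[4-({5,7-bis(benzyloxy)-2-(4-methoxyphenyl)-4-oxo-4H-chromen-8-yl}oxy)phenyl]-2,4-dioxobutyl}-4-hydroxy-2H-pyran-2-one | COc1ccc(-c2cc(=O)c3c(OCc4ccccc4)cc(OCc4ccccc4)c(Oc4ccc(C(=O)CC(=O)Cc5cc(O)cc(=O)o5)cc4)c3o2)cc1 | intermediate
11 | methyl 9-[4-({5,7-bis(benzyloxy)-2-(4-methoxyphenyl)-4-oxo-4H-chromen-8-yl}oxy)phenyl]-3,5,7,9-tetraoxononanoate (not isolated) | COc1ccc(-c2cc(=O)c3c(OCc4ccccc4)cc(OCc4ccccc4)c(Oc4ccc(C(=O)CC(=O)CC(=O)CC(=O)CC(=O)OC)cc4)c3o2)cc1 | intermediate
12 | 1-[4-({5,7-bis(benzyloxy)-2-(4-methoxyphenyl)-4-oxo-4H-chromen-8-yl}oxy)phenyl]-3-(2,4,6-trihydroxyphenyl)propane-1,3-dione (may sit as its 2-hydroxyflavanone ring tautomer) | COc1ccc(-c2cc(=O)c3c(OCc4ccccc4)cc(OCc4ccccc4)c(Oc4ccc(C(=O)CC(=O)c5c(O)cc(O)cc5O)cc4)c3o2)cc1 | intermediate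
13 | 5,7-bis(benzyloxy)-8-[4-(5,7-dihydroxy-4-oxo-4H-chromen-2-yl)phenoxy]-2-(4-methoxyphenyl)-4H-chromen-4-one | COc1ccc(-c2cc(=O)c3c(OCc4ccccc4)cc(OCc4ccccc4)c(Oc4ccc(-c5cc(=O)c6c(O)cc(O)cc6o5)cc4)c3o2)cc1 | intermediate
14 | 8-[4-(5,7-dihydroxy-4-oxo-4H-chromen-2-yl)phenoxy]-5,7-dihydroxy-2-(4-methoxyphenyl)-4H-chromen-4-one | COc1ccc(-c2cc(=O)c3c(O)cc(O)c(Oc4ccc(-c5cc(=O)c6c(O)cc(O)cc6o5)cc4)c3o2)cc1 | target

**Totals**
Total step count: 10.
Longest linear sequence: 9 steps (1 to 14 through steps 1–5 and 7–10); the pyrone branch (8 to 9) adds step 6.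

**Steps most likely to fail**

Step 8. Once the pyrone is opened, the polyketo ester may fold by aldol condensation between a chain methylene and a chain ketone to give resorcinol-type aromatics. It may also be cut by retro-Claisen methanolysis before the C4a'' carbanion reaches the ester. The fallback sets out from 7 and comes back to the route at 12; ring A'' is then bought instead of folded. Saponification (LiOH, THF/H2O, rt) gives 4-{[5,7-bis(benzyloxy)-2-(4-methoxyphenyl)-4-oxo-4H-chromen-8-yl]oxy}benzoic acid F1. Treatment with (COCl)2 and catalytic DMF in CH2Cl2 gives 4-{[5,7-bis(benzyloxy)-2-(4-methoxyphenyl)-4-oxo-4H-chromen-8-yl]oxy}benzoyl chloride F2. The tetralithium salt of purchased 2,4,6-trihydroxyacetophenone (LiN(SiMe3)2, THF, −78 °C) is then aroylated at its enolate carbon by the acid chloride, a direct Baker–Venkataraman-type C-acylation, which after acid work-up should give 12.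

Step 7. Proton transfer from the acidic product to the trianion may stall the acylation, and the carbanion may add to the chromone of the ester partner instead of the ester. The fallback sets out from 5 and comes back at 10, replacing the ester by an aldehyde so that the carbon–carbon bond forms by aldol addition at −78 °C. SNAr of 5 on 4-fluorobenzaldehyde (K2CO3, DMF, 90 °C) gives 4-{[5,7-bis(benzyloxy)-2-(4-methoxyphenyl)-4-oxo-4H-chromen-8-yl]oxy}benzaldehyde F3. Addition of the trilithium salt of 9 gives racemic 6-{4-[4-({5,7-bis(benzyloxy)-2-(4-methoxyphenyl)-4-oxo-4H-chromen-8-yl}oxy)phenyl]-4-hydroxy-2-oxobutyl}-4-hydroxy-2H-pyran-2-one F4. Oxidation of this β-hydroxy ketone with IBX (EtOAc, 75 °C) should give the 1,3-diketone 10.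

Step 3. Oxidative addition and transmetalation at the doubly ortho-substituted C8 may be slow, so that protodeiodination back to 2 takes over. The fallback sets out from 3 and comes back at 7, skipping 4 and 5 and reversing the polarity of the ether formation. An Ullmann diaryl ether coupling of 3 with methyl 4-hydroxybenzoate (CuI, picolinic acid, Cs2CO3, DMSO, 100 °C) forms the C8–O bond directly and makes no compound outside the list (F0).

Further compounds
F1 | step 8 | 4-{[5,7-bis(benzyloxy)-2-(4-methoxyphenyl)-4-oxo-4H-chromen-8-yl]oxy}benzoic acid | COc1ccc(-c2cc(=O)c3c(OCc4ccccc4)cc(OCc4ccccc4)c(Oc4ccc(C(=O)O)cc4)c3o2)cc1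
F2 | step 8 | 4-{[5,7-bis(benzyloxy)-2-(4-methoxyphenyl)-4-oxo-4H-chromen-8-yl]oxy}benzoyl chloride | COc1ccc(-c2cc(=O)c3c(OCc4ccccc4)cc(OCc4ccccc4)c(Oc4ccc(C(=O)Cl)cc4)c3o2)cc1
F3 | step 7 | 4-{[5,7-bis(benzyloxy)-2-(4-methoxyphenyl)-4-oxo-4H-chromen-8-yl]oxy}benzaldehyde | COc1ccc(-c2cc(=O)c3c(OCc4ccccc4)cc(OCc4ccccc4)c(Oc4ccc(C=O)cc4)c3o2)cc1
F4 | step 7 | racemic 6-{4-[4-({5,7-bis(benzyloxy)-2-(4-methoxyphenyl)-4-oxo-4H-chromen-8-yl}oxy)phenyl]-4-hydroxy-2-oxobutyl}-4-hydroxy-2H-pyran-2-one | COc1ccc(-c2cc(=O)c3c(OCc4ccccc4)cc(OCc4ccccc4)c(Oc4ccc(C(O)CC(=O)Cc5cc(O)cc(=O)o5)cc4)c3o2)cc1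
F0 | step 3 | none | none
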